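**Plan**
- Retrosynthesis: the two late O–acyl bonds are cut first (phenol O–angeloyl, CH2O–acetyl), then the oxirane at C(quaternary)–CH2 and CH2–O (methylene from a sulfur ylide), then the aryl–C(=O) bond (aryl Grignard plus Weinreb amide), which leaves an iodophenol ester.
- Forward: the iodoarene is allylated, reduced and isovaleroylated; iodine–magnesium exchange and acylation attach the PMB-glycolyl unit; the only ring, the oxirane, closes in step 6; PMB is then exchanged for acetate and allyl for the angelate.
- Enabling feature: the oxirane is terminal and 2,2-disubstituted. Its quaternary carbon carries the aryl ring and the CH2O arm and its other carbon is a bare CH2, so the ring CH2, the C–CH2 bond and the CH2–O bond can all come from CH2 transfer to the C=O of an aryl alkoxymethyl ketone.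
- Stereochemistry: the single stereocentre (R) is set by catalyst control in the methylene transfer (LaLi3 tris(binaphthoxide), Re-face attack). The Z-alkene is bought with angelic acid and kept by a DMAP-free mixed-anhydride esterification.
- Both oxygens flanking the ketone are carried as carbon ethers (aryl O-allyl, CH2O-PMB) and not as silyl or acyl groups, so nothing can migrate to the betaine alkoxide.

Key step: step 6

Assumption: the (R)-binaphthoxide catalyst is taken to send the ylide to the Re face of the aryl ketone (aryl read as the large group, as for aryl methyl ketones); if a first run shows the opposite sense, the (S)-ligand is used in the same step with nothing else changed.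

**Step 1**
Reactants: 1 methyl 3-hydroxy-4-iodobenzoate
Product: 2 methyl 4-iodo-3-(prop-2-en-1-yloxy)benzoate
Conditions: allyl bromide, K2CO3, DMF, rt
Reagents that add atoms: allyl bromide, C=CCBr
Why: Williamson etherification of the potassium phenoxide with a reactive allylic bromide gives a carbon-bound phenol mask that cannot migrate and that later leaves under neutral palladium catalysis.

**Step 2**
Reactants: 2 methyl 4-iodo-3-(prop-2-en-1-yloxy)benzoate
Product: 3 [4-iodo-3-(prop-2-en-1-yloxy)phenyl]methanol
Conditions: i-Bu2AlH (2.5 equiv), CH2Cl2, −78 to 0 °C; aq. KNaC4H4O6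
Reagents that add atoms: none
Why: Hydride reduction of the methyl benzoate to the benzylic alcohol by i-Bu2AlH leaves the aryl iodide and the isolated alkene untouched at low temperature.

**Step 3**
Reactants: 3 [4-iodo-3-(prop-2-en-1-yloxy)phenyl]methanol
Product: 4 [4-iodo-3-(prop-2-en-1-yloxy)phenyl]methyl 3-methylbutanoate
Conditions: 3-methylbutanoyl chloride, Et3N, DMAP (cat.), CH2Cl2, 0 °C
Reagents that add atoms: 3-methylbutanoyl chloride, CC(C)CC(=O)Cl
Why: DMAP-catalysed esterification of a primary benzylic alcohol with an acid chloride installs the isovalerate of the target early, so that it serves as its own protecting group.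

**Step 4**
Reactants: 5 4-methoxybenzyl alcohol; 6 2-chloro-N-methoxy-N-methylacetamide
Product: 8 N-methoxy-2-[(4-methoxyphenyl)methoxy]-N-methylacetamide, via sodium 4-methoxybenzyl oxide 7 (not isolated)
Conditions: 5, NaH, THF, 0 °C; then 6, Bu4NI (cat.), 0 °C to rt
Reagents that add atoms: none
Why: Williamson ether synthesis, in which alkoxide 7 displaces the activated α-chloride by SN2 while the Weinreb amide carbonyl is a poor acceptor for an alkoxide.

**Step 5**
Reactants: 4 [4-iodo-3-(prop-2-en-1-yloxy)phenyl]methyl 3-methylbutanoate; 8 N-methoxy-2-[(4-methoxyphenyl)methoxy]-N-methylacetamide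
Product: 11 {4-{2-[(4-methoxyphenyl)methoxy]acetyl}-3-(prop-2-en-1-yloxy)phenyl}methyl 3-methylbutanoate, via arylmagnesium chloride 9 (not isolated), via tetrahedral magnesium hemiaminal 10 (not isolated)
Conditions: iPrMgCl·LiCl (1.05 equiv), THF, −20 °C; then 8 (1.2 equiv), −20 to 0 °C; aq. NH4Cl
Reagents that add atoms: none
Why: Iodine–magnesium exchange with the LiCl-activated Grignard reagent at low temperature tolerates the aliphatic ester, and the Weinreb ketone synthesis stops at chelate 10, which releases the ketone only on work-up.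

**Step 6**
Reactants: 11 {4-{2-[(4-methoxyphenyl)methoxy]acetyl}-3-(prop-2-en-1-yloxy)phenyl}methyl 3-methylbutanoate; 12 trimethylsulfoxonium chloride
Product: 15 {4-[(2R)-2-{[(4-methoxyphenyl)methoxy]methyl}oxiran-2-yl]-3-(prop-2-en-1-yloxy)phenyl}methyl 3-methylbutanoate, via dimethylsulfoxonium methylide 13 (not isolated), via sulfoxonium betaine 14 (not isolated)
Conditions: 12, NaH, THF, reflux, filtered; ylide solution (1.2 equiv) added to 11, LaLi3[(R)-binaphthoxide]3 (5 mol%), (2,4,6-(MeO)3C6H2)3P=O (5 mol%), 5 Å molecular sieves, THF, rt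
Reagents that add atoms: none
Why: Catalytic asymmetric Corey–Chaykovsky epoxidation: the ketone oxygen of 11 is bound at the trivalent lanthanum centre of LaLi3[(R)-binaphthoxide]3 (made more selective by the phosphine oxide), ylide 13 is held at a neighbouring lithium binaphthoxide oxygen, and its carbon adds to the carbonyl carbon to give betaine 14. The alkoxide of 14 then expels dimethyl sulfoxide from the adjacent CH2 in a 3-exo-tet closure, which forms the oxirane, the only ring made in the route. The closest known reaction is this same catalytic methylene transfer to aryl methyl ketones, known to give 2,2-disubstituted terminal epoxides with high enantioselectivity; a CH2OPMB arm in place of methyl and an ortho alkoxy group on the ring are the untested elements. The single new stereocentre is set by the catalyst alone, which must deliver CH2 to the Re face of the carbonyl (O > CH2OPMB > aryl) by reading the twisted ortho-substituted aryl group as large and the CH2O arm as small, giving (R)-15. Chemoselectivity for the ketone over the remote isovalerate is needed and should follow from the far higher electrophilicity of the lanthanum-bound ketone, the near-stoichiometric amount of ylide and room temperature. Because both oxygens next to the carbonyl are carbon ethers (allyl and 4-methoxybenzyl), no group can migrate to the betaine alkoxide and no phenoxide can arise to attack the CH2–S carbon, which keeps the closure on the 3-exo path.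

**Step 7**
Reactants: 15 {4-[(2R)-2-{[(4-methoxyphenyl)methoxy]methyl}oxiran-2-yl]-3-(prop-2-en-1-yloxy)phenyl}methyl 3-methylbutanoate
Product: 16 {4-[(2S)-2-(hydroxymethyl)oxiran-2-yl]-3-(prop-2-en-1-yloxy)phenyl}methyl 3-methylbutanoate
Conditions: DDQ (1.3 equiv), CH2Cl2/aq. NaH2PO4–Na2HPO4 (pH 7), 0 °C to rt
Reagents that add atoms: none
Why: Oxidative cleavage of the 4-methoxybenzyl ether by DDQ at buffered neutral pH spares the acid-labile benzylic oxirane, the allyl ether and the ester; a Payne shift of the product would be degenerate and cannot erode the stereocentre (the descriptor changes to S only because the CIP ranking changes).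

**Step 8**
Reactants: 16 {4-[(2S)-2-(hydroxymethyl)oxiran-2-yl]-3-(prop-2-en-1-yloxy)phenyl}methyl 3-methylbutanoate
Product: 17 {4-[(2R)-2-(acetyloxymethyl)oxiran-2-yl]-3-(prop-2-en-1-yloxy)phenyl}methyl 3-methylbutanoate
Conditions: Ac2O, pyridine, DMAP (cat.), CH2Cl2, 0 °C
Reagents that add atoms: acetic anhydride, CC(=O)OC(C)=O
Why: DMAP-catalysed acetylation of the primary alcohol runs under mildly basic conditions that the oxirane tolerates.

**Step 9**
Reactants: 17 {4-[(2R)-2-(acetyloxymethyl)oxiran-2-yl]-3-(prop-2-en-1-yloxy)phenyl}methyl 3-methylbutanoate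
Product: 18 {4-[(2R)-2-(acetyloxymethyl)oxiran-2-yl]-3-hydroxyphenyl}methyl 3-methylbutanoate
Conditions: Pd(PPh3)4 (5 mol%), PhNHMe (3 equiv), THF, rt
Reagents that add atoms: none
Why: Tsuji–Trost deallylation, in which zerovalent palladium ionises the aryl allyl ether to a π-allyl complex that N-methylaniline intercepts, frees the phenol without acid, strong base or fluoride; the phenol is not stored but used at once.

**Step 10**
Reactants: 18 {4-[(2R)-2-(acetyloxymethyl)oxiran-2-yl]-3-hydroxyphenyl}methyl 3-methylbutanoate; 19 angelic acid, (2Z)-2-methylbut-2-enoic acid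
Product: 21 2-[(2R)-2-(acetyloxymethyl)oxiran-2-yl]-5-[(3-methylbutanoyloxy)methyl]phenyl (2Z)-2-methylbut-2-enoate (CNP0212475.1), via angeloyl trichlorobenzoyl anhydride 20 (not isolated)
Conditions: 19, 2,4,6-Cl3C6H2COCl, Et3N, toluene, rt, filtered; then 18, Et3N, 0 °C to rt
Reagents that add atoms: none
Why: Yamaguchi-type esterification, in which the phenol attacks the unhindered angeloyl carbonyl of pre-formed 20 (the other carbonyl is shielded by two ortho chlorines), acylates the phenoxide as soon as it forms and, without DMAP or an acyl chloride, should keep the Z-alkene from isomerising to the tiglate.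

**Compound list**
1 | methyl 3-hydroxy-4-iodobenzoate | COC(=O)c1ccc(I)c(O)c1 | starting material
2 | methyl 4-iodo-3-(prop-2-en-1-yloxy)benzoate | COC(=O)c1ccc(I)c(OCC=C)c1 | intermediate
3 | [4-iodo-3-(prop-2-en-1-yloxy)phenyl]methanol | OCc1ccc(I)c(OCC=C)c1 | intermediate
4 | [4-iodo-3-(prop-2-en-1-yloxy)phenyl]methyl 3-methylbutanoate | CC(C)CC(=O)OCc1ccc(I)c(OCC=C)c1 | intermediate
5 | 4-methoxybenzyl alcohol | COc1ccc(CO)cc1 | starting material
6 | 2-chloro-N-methoxy-N-methylacetamide | CON(C)C(=O)CCl | starting material
7 | sodium 4-methoxybenzyl oxide | [Na+].[O-]Cc1ccc(OC)cc1 | intermediate (not isolated)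
8 | N-methoxy-2-[(4-methoxyphenyl)methoxy]-N-methylacetamide | CON(C)C(=O)COCc1ccc(OC)cc1 | intermediate
9 | chloro{4-[(3-methylbutanoyloxy)methyl]-2-(prop-2-en-1-yloxy)phenyl}magnesium (LiCl complex) | CC(C)CC(=O)OCc1ccc([Mg]Cl)c(OCC=C)c1 | intermediate (not isolated)
10 | chloromagnesium 1-[methoxy(methyl)amino]-2-[(4-methoxyphenyl)methoxy]-1-{4-[(3-methylbutanoyloxy)methyl]-2-(prop-2-en-1-yloxy)phenyl}ethan-1-olate | CC(C)CC(=O)OCc1ccc(C(O[Mg]Cl)(COCc2ccc(OC)cc2)N(C)OC)c(OCC=C)c1 | intermediate (not isolated)
11 | {4-{2-[(4-methoxyphenyl)methoxy]acetyl}-3-(prop-2-en-1-yloxy)phenyl}methyl 3-methylbutanoate | CC(C)CC(=O)OCc1ccc(C(=O)COCc2ccc(OC)cc2)c(OCC=C)c1 | intermediate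
12 | trimethylsulfoxonium chloride | C[S+](C)(C)=O.[Cl-] | starting material
13 | dimethylsulfoxonium methylide | [CH2-][S+](C)(C)=O | intermediate (not isolated)
14 | (2S)-1-[dimethyl(oxo)sulfonio]-3-[(4-methoxyphenyl)methoxy]-2-{4-[(3-methylbutanoyloxy)methyl]-2-(prop-2-en-1-yloxy)phenyl}propan-2-olate | CC(C)CC(=O)OCc1ccc([C@]([O-])(COCc2ccc(OC)cc2)C[S+](C)(C)=O)c(OCC=C)c1 | intermediate (not isolated)
15 | {4-[(2R)-2-{[(4-methoxyphenyl)methoxy]methyl}oxiran-2-yl]-3-(prop-2-en-1-yloxy)phenyl}methyl 3-methylbutanoate | CC(C)CC(=O)OCc1ccc([C@]2(COCc3ccc(OC)cc3)CO2)c(OCC=C)c1 | intermediate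
16 | {4-[(2S)-2-(hydroxymethyl)oxiran-2-yl]-3-(prop-2-en-1-yloxy)phenyl}methyl 3-methylbutanoate | CC(C)CC(=O)OCc1ccc([C@]2(CO)CO2)c(OCC=C)c1 | intermediate
17 | {4-[(2R)-2-(acetyloxymethyl)oxiran-2-yl]-3-(prop-2-en-1-yloxy)phenyl}methyl 3-methylbutanoate | CC(C)CC(=O)OCc1ccc([C@]2(COC(C)=O)CO2)c(OCC=C)c1 | intermediate
18 | {4-[(2R)-2-(acetyloxymethyl)oxiran-2-yl]-3-hydroxyphenyl}methyl 3-methylbutanoate | CC(C)CC(=O)OCc1ccc([C@]2(COC(C)=O)CO2)c(O)c1 | intermediate
19 | angelic acid, (2Z)-2-methylbut-2-enoic acid | C/C=C(/C)C(=O)O | starting material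
20 | (2Z)-2-methylbut-2-enoic 2,4,6-trichlorobenzoic anhydride | C/C=C(/C)C(=O)OC(=O)c1c(Cl)cc(Cl)cc1Cl | intermediate (not isolated)
21 | 2-[(2R)-2-(acetyloxymethyl)oxiran-2-yl]-5-[(3-methylbutanoyloxy)methyl]phenyl (2Z)-2-methylbut-2-enoate | C/C=C(/C)C(=O)Oc1cc(COC(=O)CC(C)C)ccc1[C@]1(COC(C)=O)CO1 | target

Total step count: 10. Longest linear sequence: 9 steps (steps 1, 2, 3, 5, 6, 7, 8, 9, 10 from compound 1); step 4 is a one-step side branch.

**Steps most likely to fail**

Step 6. The ylide may add with poor facial discrimination, because the CH2OPMB arm is bulkier than methyl and both ether oxygens can chelate the lanthanum or lithium sites. The hindered ortho-substituted ketone may also react so slowly that attack on the ester begins to compete. The fallback sets out from ketone 11 and takes the stereocentre from a hydroxyl-directed epoxidation instead. Wittig methylenation (Ph3PCH3Br, KOtBu, THF, 0 °C) should give the alkene {4-{3-[(4-methoxyphenyl)methoxy]prop-1-en-2-yl}-3-(prop-2-en-1-yloxy)phenyl}methyl 3-methylbutanoate F1. DDQ at buffered pH 7 then removes the PMB group to give the allylic alcohol {4-(3-hydroxyprop-1-en-2-yl)-3-(prop-2-en-1-yloxy)phenyl}methyl 3-methylbutanoate F2. Katsuki–Sharpless epoxidation (Ti(OiPr)4, L-(+)-diisopropyl tartrate, t-BuOOH, 4 Å molecular sieves, CH2Cl2, −20 °C) acts only on the allylic alcohol and leaves the allyl ether alkene alone. The L-(+)-tartrate is chosen because it gives the (S) series of 2-substituted glycidols, so the product should be glycidol 16, where the route is rejoined.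

Step 9. Once the ortho hydroxyl is free it may open the neighbouring oxirane (cyclisation to a dihydrobenzofuranol, or ionisation of the benzylic C–O bond) before it can be acylated. The fallback sets out from 17 and never liberates the phenol. Deallylation is run as a silyl transfer (Pd(PPh3)4, N-(trimethylsilyl)morpholine, THF, rt), so that the phenoxide is silylated as it leaves palladium. This should give {4-[(2R)-2-(acetyloxymethyl)oxiran-2-yl]-3-[(trimethylsilyl)oxy]phenyl}methyl 3-methylbutanoate F3, used crude. Bu4NF (1 equiv) is then added slowly at −20 °C to F3 in the presence of an excess of pre-formed mixed anhydride 20, so that each phenoxide is acylated as it is unmasked, and the route is rejoined at target 21.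

Step 5. The aryl Grignard 9, or iPrMgCl before the exchange is complete, may add to the isovalerate of a second molecule, or the exchange may be too slow on the electron-rich ring at the low temperature the ester requires. The fallback sets out from alcohol 3 and forms the ketone before the ester. Compound 3 is deprotonated with MeMgCl (1 equiv, THF, −20 °C) and exchanged with iPrMgCl·LiCl, now at up to 0 °C since no ester is present. Acylation with Weinreb amide 8 should give 1-[4-(hydroxymethyl)-2-(prop-2-en-1-yloxy)phenyl]-2-[(4-methoxyphenyl)methoxy]ethan-1-one F4. Esterification with 3-methylbutanoyl chloride (Et3N, DMAP, CH2Cl2, 0 °C) then rejoins the route at ketone 11.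

**Further compounds**
F1 | step 6 | {4-{3-[(4-methoxyphenyl)methoxy]prop-1-en-2-yl}-3-(prop-2-en-1-yloxy)phenyl}methyl 3-methylbutanoate | CC(C)CC(=O)OCc1ccc(C(=C)COCc2ccc(OC)cc2)c(OCC=C)c1
F2 | step 6 | {4-(3-hydroxyprop-1-en-2-yl)-3-(prop-2-en-1-yloxy)phenyl}methyl 3-methylbutanoate | CC(C)CC(=O)OCc1ccc(C(=C)CO)c(OCC=C)c1
F3 | step 9 | {4-[(2R)-2-(acetyloxymethyl)oxiran-2-yl]-3-[(trimethylsilyl)oxy]phenyl}methyl 3-methylbutanoate | CC(C)CC(=O)OCc1ccc([C@]2(COC(C)=O)CO2)c(O[Si](C)(C)C)c1
F4 | step 5 | 1-[4-(hydroxymethyl)-2-(prop-2-en-1-yloxy)phenyl]-2-[(4-methoxyphenyl)methoxy]ethan-1-one | OCc1ccc(C(=O)COCc2ccc(OC)cc2)c(OCC=C)c1
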